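(The data stem from a simulated flask on assumed constants; the scatter is artificial.)

The nucleophile and the protic impurity stand at the same charge in teal and violet, and the feed takes the same time, so the electrophile charge is what differs between these two runs.

| setting | teal | violet | flask |
|---|---|---|---|
| electrophile | 55 mM (fed, over 20 min) | 86 mM (fed, over 20 min) | 39 mM (fed, over 20 min) |
| nucleophile | 39 mM | 39 mM | 39.0 mM |
| protic impurity | 39 mM | 39 mM | 39.0 mM |
| remark | run made earlier | run made earlier |  |
| time |  |  | 50 min |

| run | time / min | electrophile / % | target / % |
|---|---|---|---|
| teal | 8.00 | 26.0 | 6.6 |
| teal | 20.0 | 72.2 | 14.7 |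
| teal | 40.0 | 65.8 | 17.4 |
| teal | 60.0 | 64.4 | 18.8 |
| violet | 8.00 | 28.1 | 8.8 |
| violet | 20.0 | 79.5 | 12.3 |
| violet | 40.0 | 75.7 | 13.4 |
| violet | 60.0 | 71.6 | 14.6 |

(standard deviation of a reading: 1 percentage point)

- part of the electrophile that has reacted at 50 min
- share of free nucleophile in free nucleophile and protonated nucleophile together, at 50 min

- percentages count the whole charge, also what has not yet gone in
- the earlier runs do not show how much of nucleophile is bound; that part of a forecast is a guess

Take the mean of the readings at 40.0 min and 60.0 min to stand for 50 min, and count the reacted electrophile as a fraction of the nucleophile charge: the uptake. Teal reads 0.492, violet 0.581. Between them stands 0.371. That number is the charge order, the slope of log uptake against log electrophile charge at fixed charges of nucleophile and protic impurity. Order one is the pseudo-first-order picture, with the reacted fraction unchanged by the charge. Order zero is a fixed uptake, with the nucleophile as limiting reagent. The reading stands between the two.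

Now ask a different column. Target makes up 51.9% of the reacted electrophile in teal and 53.1% in violet, so its amount should climb with the same order. The target readings give 0.425. Carry teal down to the flask's charge with each order: the reacted part comes to 43.3% and 42.5%. The two columns are separate readings and part by 0.8 percentage points, so commit to 43.3%. The readings do not show bound nucleophile, so give its share no number.

The forecast stands at 44% reacted and a free share of 8%, by its own words “a rough guess”.

The flask gives 43.5% reacted and a free share of 14.9%.

    electrophile + nucleophile → acid set free + target (k = 0.0790 M⁻¹ s⁻¹)
    nucleophile + acid set free ⇌ protonated nucleophile, settled at all times (K = 460 M⁻¹)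
    nucleophile + protic impurity → quenched reagent (k = 0.00390 M⁻¹ s⁻¹)
    nucleophile + target → over-reaction product (k = 0.150 M⁻¹ s⁻¹)
    nucleophile ⇌ dormant form (K = 1.40, k = 5.80 × 10⁻⁴ s⁻¹)

Read the order again from teal to the flask: 0.358. Carry 0.371 to the neighbour with 16 mM of electrophile: it gives 75.8% reacted. That neighbour shows 67.9%, an order of 0.501, higher than the carried one. The flask itself has not come to rest at 50 min, with free nucleophile at 2.07% of its charge. By 500 min, electrophile falls from 56.5% to 43.2%, target moves from 21.2% to 23.0%, and over-reaction product climbs from 22.4% to 33.8%. The reacted part then reaches 56.8%, more than at 50 min.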